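Percent of the charge was the unit in which I laid the two runs side by side. The grey run is the asked flask itself, followed to 3.00 d, and the violet run is its neighbour, started from 0.56 M against 0.83 M.

| flask | starting material | remark | time |
|---|---|---|---|
| grey | 0.83 M | the very flask that is asked about, followed so far |  |
| violet | 0.56 M | run made earlier |  |
| flask | 0.83 M |  | 15 d |

| run | time / d | target / % | side product / % |
|---|---|---|---|
| grey | 0.167 | 8.5 | 1.2 |
| grey | 0.500 | 15.9 | 6.4 |
| grey | 0.833 | 19.1 | 11.4 |
| grey | 1.25 | 20.3 | 16.9 |
| grey | 1.67 | 20.4 | 20.3 |
| grey | 2.50 | 20.1 | 24.0 |
| grey | 3.00 | 20.4 | 25.3 |
| violet | 0.833 | 19.4 | 11.3 |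
| violet | 1.25 | 20.3 | 17.2 |
| violet | 2.08 | 19.9 | 23.2 |
| violet | 3.00 | 20.6 | 25.7 |
| violet | 5.00 | 20.3 | 26.7 |
| violet | 6.00 | 19.9 | 26.9 |
| violet | 10.0 | 20.2 | 27.3 |

(readings scatter by 0.3 percentage points)

- for target the crystals are counted in
- as a solid, counted per litre of solution: crystals
- steps thought possible: intermediate A <-> intermediate C; starting material -> intermediate C; crystals <-> target; intermediate B -> side product; starting material -> intermediate A; starting material -> target; starting material -> intermediate B

* share of target in target plus side product at 25 min
* share of target in target plus side product at 12 h
* share of target in target plus side product at 15 d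

At 3.00 d the share of target in target plus side product read 44.6 % in grey and 44.5 % in violet. Because these match across charges differing by a factor of 1.48, I took the split between the two products to be independent of charge, as first-order steps give, and let violet show grey's later course.

Violet's target stayed near 20.2 % while its side product climbed to 27.3 %. Those last violet readings gave 42.5 %, and this end share, the selectivity once both products have stopped moving, was my number, a reading with its scatter, for the end of the grey flask.

How fast that end is approached I read from violet's side product: between 2.08 d and 3.00 d its distance from the last reading shrank at a pace that reads as one halving in 0.678 d. At that pace the asked time lies 7.38 halvings beyond violet's last reading. At 0.500 d the grey reading itself gave a share of 71.3 %.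

The forecast gave 98.7 %, 71.7 % and 42.5 %, on the ground that “the target forms directly from starting material, while side product arrives late through intermediate B”.

The flask gave 98.7 %, 72.4 % and 43.3 %.

    intermediate A ⇌ intermediate C (K = 0.600, k = 0.750 h⁻¹)
    starting material → intermediate C (k = 0.00560 h⁻¹)
    crystals ⇌ target, rate k3*(cs3 - [target]) while solid is left; crystals form when [target] > cs3 (solubility = 0.210 M, k = 18.0 h⁻¹)
    intermediate B → side product (k = 0.0480 h⁻¹)
    starting material → intermediate A (k = 0.0610 h⁻¹)
    starting material → target (k = 0.0260 h⁻¹)
    starting material → intermediate B (k = 0.0340 h⁻¹)

Of the two steps from starting material toward the products, the one to target carries 43.3 % of their summed constants. I put the end share of 42.5 % to a further flask charged with 1.4 M of starting material. That flask held more crystals than the asked flask, 5.54 % at 15.0 d, counted within its target of 20.5 % beside 26.9 % side product, and its share ended at 43.3 %.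

The readings were generated by integration with made-up constants; the scatter is artificial.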